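The small charge of the beta run, a quarter of the zeta charge, read 60 % target and 15 % isomer of the product at 12.0 h. The zeta run read 58 % and 17 % at 12.0 h. The flask lay between them in substrate, with the same partner, so I reckoned in fractions of the charge.

| flask | substrate | partner | remark | time |
|---|---|---|---|---|
| beta | 0.25 M | 2.5 M | run made earlier |  |
| zeta | 1 M | 2.5 M | run made earlier |  |
| flask | 0.50 M | 2.50 M |  | 10 h |

| run | time / h | target / % | isomer of the product / % |
|---|---|---|---|
| beta | 1.00 | 7 | 8 |
| beta | 1.50 | 20 | 4 |
| beta | 2.50 | 30 | 7 |
| beta | 4.00 | 46 | 6 |
| beta | 8.00 | 60 | 10 |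
| beta | 12.0 | 60 | 15 |
| zeta | 0.833 | 9 | 2 |
| zeta | 2.50 | 28 | 7 |
| zeta | 4.00 | 35 | 10 |
| zeta | 6.00 | 52 | 13 |
| zeta | 10.0 | 52 | 16 |
| zeta | 12.0 | 58 | 17 |

(readings scatter by 2 percentage points)



- ratio of target to isomer of the product at 12 min
- ratio of target to isomer of the product at 80 min
- ratio of target to isomer of the product at 10 h
- which of target and isomer of the product there is more of at 10 h

The thing to watch was the split, a selectivity factor: the summed target readings of both runs over their summed isomer readings. It came to 3.97. Next I took the target fraction at the end as the mean of beta at 8.00 h and zeta at 10.0 h, which gave 56.0 %. Dividing by the split gave an estimate of 14.1 % isomer of the product, so I put target ahead. The first zeta reading, 9 % against 2 %, already stood near the split, so I committed to the split at 12 min, 80 min and 10 h, though 12 min lay before any reading.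

The weak link was the pooling, since beta alone gave 4.46 and zeta 3.60. That gap of 0.860 stood against a scatter of 0.514 from the isomer readings. It was smaller than 2 such deviations, so I kept the pooled split.

The forecast gave 4.7, 4.5 and 4, with target ahead, and said of the zeta run that it had “the ratio steady near 4 from the first reading”.

The flask gave 4.30, 4.28 and 4.07, with 59.2 % target against 14.5 % isomer of the product at 10 h.

    substrate + partner → intermediate + released group (k = 1.23 L mol⁻¹ h⁻¹)
    intermediate ⇌ target (K = 7.08, k = 0.251 h⁻¹)
    intermediate ⇌ isomer of the product (K = 2.17, k = 0.0584 h⁻¹)
    partner → decomposed reagent (k = 1.35 h⁻¹)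

I then tried the split on a neighbour flask, the same flask but charged with 1.5 M of partner. Its target reached 45.7 % at 10.0 h, and dividing by the split gave 11.5 % isomer of the product, where that flask held 11.2 %. Its ratio at 10 h was 4.08, with partner at 0 % and substrate still at 34.4 %.

Readings and results were computed with constants of no real substance; the scatter is artificial.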